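**Assumption:** the target is taken as the H-bonded enol tautomer drawn (keto and enol forms equilibrate). Descriptors used throughout: cyclohexene C1 (OAr) = R, C4 (OH) = S, C6 (side chain) = R; side-chain C2′ = S. OAr and OH are cis to each other and trans to the side chain.

## Retrosynthetic overview

1. The cyclohexene ring is not built. It is the benzene ring of 3-bromotoluene (1), N-arylated with 2-(methoxymethyl)pyrrolidine (2) to give 3, then dearomatised by Birch reduction to the chiral, unconjugated enamine 4 (key step).
2. C6–C2′ bond: enamine 4 + dienone 7 (from crotonoyl chloride 5 + isobutenyl Grignard 6) gives keto-enone 8. Both carbon stereocentres are set here.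
3. Ring adjustment: 8 → dienyl triflate 9 → α-turmerone 10 → vinyl epoxide 11.
4. Aryl ether C–O bond: Pd π-allyl opening of 11 by vanillin (12) gives 13 (cis-1,4; sets the two oxygenated stereocentres).
5. Curcuminoid C=C bond: boron-templated condensation of 13 with half-curcuminoid 16 (from 4-hydroxybenzaldehyde 14 + acetylacetone 15) gives target 17. No carbocycle is formed; all three six-membered rings come from aromatic starting materials, and the only ring made is the transient oxirane of 11.

## Route

**Step 1**
Reactants: 1, 3-bromotoluene; 2, 2-(methoxymethyl)pyrrolidine (the enantiomer that delivers the drawn configuration of 8 in step 4)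
Product: 3, 2-(methoxymethyl)-1-(3-methylphenyl)pyrrolidine
Conditions: Pd2(dba)3 (1 mol%), RuPhos (2.4 mol%), NaOtBu, toluene, 90 °C
Reagents that add atoms: none
Why: Buchwald–Hartwig N-arylation of a secondary amine; the pyrrolidine stereocentre is not involved.

**Step 2 (key step)**
Reactants: 3
Product: 4, 2-(methoxymethyl)-1-(5-methylcyclohexa-1,4-dien-1-yl)pyrrolidine
Conditions: Li (3 equiv), NH3(l)/THF, t-BuOH (2.5 equiv), −78 → −33 °C; isoprene quench; evaporate NH3; pentane extraction under Ar; used crude
Reagents that add atoms: none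
Why: Birch reduction keeps the amino donor and the methyl on sp2 carbons, so only the 1-amino-1,4-diene forms; this unconjugated enamine cannot be made from the ketone (which gives the conjugated dienamine) and its only nucleophilic carbon is para to C–Me; no stereocentre is formed.

**Step 3**
Reactants: 5, (E)-crotonoyl chloride; 6, 2-methylprop-1-enylmagnesium bromide
Product: 7, (E)-2-methylhepta-2,5-dien-4-one
Conditions: 6, ZnCl2, THF, 0 °C; then 5, Pd(PPh3)4 (2 mol%), 0 °C → rt
Reagents that add atoms: none
Why: Negishi acylation of the alkenylzinc gives the divinyl ketone without over-addition or conjugate addition, and the E geometry of the crotonyl unit is retained.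

**Step 4**
Reactants: 4 (1.2 equiv); 7 (1.0 equiv)
Product: 8, (6R)-3-methyl-6-[(2S)-6-methyl-4-oxohept-5-en-2-yl]cyclohex-3-en-1-one
Conditions: MeCN, −20 °C → rt, 24 h; then AcOH/NaOAc/H2O (pH ≈ 5), 0 °C; 2 recovered by acid–base extraction
Reagents that add atoms: water, O (ring carbonyl oxygen)
Why: Stork enamine Michael addition through a hetero-Diels–Alder-like synclinal transition state: the s-cis enone (C=O over N) reacts at its less hindered crotyl terminus on the enamine face anti to the CH2OMe arm; with the appropriate enantiomer of 4 this sets C6 = R and, from the E-alkene, C2′ = S (syn). Afterwards enamine/enol formation goes only toward the doubly activated C2, so C6 does not epimerise. The reaction type is known (additions of 2-(methoxymethyl)pyrrolidine enamines to nitroalkenes); the level of induction with an enone acceptor is an extrapolation.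

**Step 5**
Reactants: 8
Product: 9, (6R)-3-methyl-6-[(2S)-6-methyl-4-oxohept-5-en-2-yl]cyclohexa-1,3-dien-1-yl trifluoromethanesulfonate
Conditions: KHMDS (1.05 equiv), THF, −78 °C, 15 min; PhNTf2 (1.1 equiv), −78 → −30 °C
Reagents that add atoms: N-phenyl-bis(trifluoromethanesulfonimide), O=S(=O)(N(c1ccccc1)S(=O)(=O)C(F)(F)F)C(F)(F)F
Why: The C2 protons (α to C=O and allylic) are by far the most acidic in the molecule, so one equivalent of base gives the linear ring dienolate, which is O-triflated; C6–H and the side-chain ketone are not touched.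

**Step 6**
Reactants: 9
Product: 10, (6S)-2-methyl-6-[(1R)-4-methylcyclohexa-2,4-dien-1-yl]hept-2-en-4-one (α-turmerone)
Conditions: Pd(OAc)2 (3 mol%), PPh3 (6 mol%), n-Bu3N, HCO2H, DMF, 40 °C
Reagents that add atoms: none
Why: Pd-catalysed formate reduction of the dienyl triflate (oxidative addition, formate decarboxylation, C–H reductive elimination) leaves the 1,3-diene in place and tolerates the hindered enone; stereocentres are untouched.

**Step 7**
Reactants: 10
Product: 11, (6S)-2-methyl-6-[(1R,4R,6S)-1-methyl-7-oxabicyclo[4.1.0]hept-2-en-4-yl]hept-2-en-4-one (epoxide anti to the side chain)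
Conditions: ent-Shi ketone (L-fructose-derived, 0.3 equiv), Oxone, K2CO3, n-Bu4NHSO4, MeCN/DMM–aq. Na2B4O7/EDTA (pH 10.5), 0 °C; used crude
Reagents that add atoms: Oxone (potassium peroxymonosulfate), [K+].OOS(=O)(=O)[O-]
Why: Shi dioxirane epoxidation picks the electron-rich trisubstituted alkene of the diene (the enone alkene is inert); by the spiro transition-state model (D-catalyst gives (R,R)-1-phenylcyclohexene oxide) the L-catalyst delivers oxygen to the face anti to the side chain, which is also the substrate-preferred face.

**Step 8**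
Reactants: 11; 12, vanillin (1.2 equiv)
Product: 13, 4-{[(1R,4S,6R)-4-hydroxy-3-methyl-6-[(2S)-6-methyl-4-oxohept-5-en-2-yl]cyclohex-2-en-1-yl]oxy}-3-methoxybenzaldehyde
Conditions: Pd2(dba)3·CHCl3 (2.5 mol%), PPh3 (10 mol%), THF, 0 °C → rt
Reagents that add atoms: none
Why: Tsuji–Trost opening of the vinyl epoxide: Pd(0) ionises the tertiary allylic C–O with inversion, the alkoxide deprotonates vanillin, and the phenoxide attacks the distal secondary allyl terminus anti to Pd. Net retention gives the cis-1,4-hydroxy aryl ether (C1 = R, C4 = S) without any diol differentiation.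

**Step 9**
Reactants: 14, 4-hydroxybenzaldehyde; 15, acetylacetone (3 equiv)
Product: 16, (E)-6-(4-hydroxyphenyl)hex-5-ene-2,4-dione
Conditions: B2O3, EtOAc, 70 °C; B(On-Bu)3, n-BuNH2 (cat.); then 0.4 M HCl, 50 °C
Reagents that add atoms: none
Why: Pabon boron-chelate aldol condensation; excess acetylacetone stops at the mono-adduct and the chelate blocks the central CH2.

**Step 10**
Reactants: 13; 16 (1.3 equiv)
Product: 17, (1E,4Z,6E)-5-hydroxy-7-[4-{[(1R,4S,6R)-4-hydroxy-3-methyl-6-[(2S)-6-methyl-4-oxohept-5-en-2-yl]cyclohex-2-en-1-yl]oxy}-3-methoxyphenyl]-1-(4-hydroxyphenyl)hepta-1,4,6-trien-3-one (target)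
Conditions: 16, B2O3, DMF, 50 °C; then 13, B(On-Bu)3, n-BuNH2 (0.3 equiv, slow addition), 50 °C; then 10% aq. AcOH, rt
Reagents that add atoms: none
Why: Pabon condensation of the boron-activated terminal methyl of 16 with the aryl aldehyde gives the E-enone; the unactivated side-chain ketone, free allylic alcohol and allylic aryl ether are expected to survive these mildly basic conditions and the weak-acid work-up.

## Compound list

1 | 3-bromotoluene | Cc1cccc(Br)c1 | starting material
2 | 2-(methoxymethyl)pyrrolidine | COCC1CCCN1 | starting material (recovered in step 4; one enantiomer, hand not drawn in 2–4)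
3 | 2-(methoxymethyl)-1-(3-methylphenyl)pyrrolidine | COCC1CCCN1c1cccc(C)c1 | intermediate
4 | 2-(methoxymethyl)-1-(5-methylcyclohexa-1,4-dien-1-yl)pyrrolidine | COCC1CCCN1C1=CCC=C(C)C1 | intermediate
5 | (E)-crotonoyl chloride | C/C=C/C(Cl)=O | starting material
6 | 2-methylprop-1-enylmagnesium bromide | CC(C)=C[Mg]Br | starting material
7 | (E)-2-methylhepta-2,5-dien-4-one | C/C=C/C(=O)C=C(C)C | intermediate
8 | (6R)-3-methyl-6-[(2S)-6-methyl-4-oxohept-5-en-2-yl]cyclohex-3-en-1-one | O=C1CC(C)=CC[C@@H]1[C@@H](C)CC(=O)C=C(C)C | intermediate
9 | (6R)-3-methyl-6-[(2S)-6-methyl-4-oxohept-5-en-2-yl]cyclohexa-1,3-dien-1-yl triflate | O=S(=O)(OC1=CC(C)=CC[C@@H]1[C@@H](C)CC(=O)C=C(C)C)C(F)(F)F | intermediate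
10 | (6S)-2-methyl-6-[(1R)-4-methylcyclohexa-2,4-dien-1-yl]hept-2-en-4-one | C1=CC(C)=CC[C@@H]1[C@@H](C)CC(=O)C=C(C)C | intermediate
11 | (6S)-2-methyl-6-[(1R,4R,6S)-1-methyl-7-oxabicyclo[4.1.0]hept-2-en-4-yl]hept-2-en-4-one | C1=C[C@@]2(C)O[C@H]2C[C@@H]1[C@@H](C)CC(=O)C=C(C)C | intermediate
12 | vanillin | COc1cc(C=O)ccc1O | starting material
13 | 4-{[(1R,4S,6R)-4-hydroxy-3-methyl-6-[(2S)-6-methyl-4-oxohept-5-en-2-yl]cyclohex-2-en-1-yl]oxy}-3-methoxybenzaldehyde | COc1cc(C=O)ccc1O[C@H]1C=C(C)[C@@H](O)C[C@@H]1[C@@H](C)CC(=O)C=C(C)C | intermediate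
14 | 4-hydroxybenzaldehyde | O=Cc1ccc(O)cc1 | starting material
15 | acetylacetone | CC(=O)CC(C)=O | starting material
16 | (E)-6-(4-hydroxyphenyl)hex-5-ene-2,4-dione | CC(=O)CC(=O)/C=C/c1ccc(O)cc1 | intermediate
17 | demethoxybisabolocurcumin ether | COc1cc(/C=C/C(O)=C/C(=O)/C=C/c2ccc(O)cc2)ccc1O[C@H]1C=C(C)[C@@H](O)C[C@@H]1[C@@H](C)CC(=O)C=C(C)C | target

## Summary

Total steps: 10. Longest linear sequence: 8 (steps 1, 2, 4, 5, 6, 7, 8, 10). No protecting groups.

Three steps most likely to fail:

- **Step 2 (Birch reduction of the N-aryl amine).** Risks are over-reduction and isomerisation of 4 to the conjugated dienamine, which would then react as a Diels–Alder diene. Fallback: move to the oxygen series. Birch-reduce 3-methylanisole to the stable enol ether 1-methoxy-5-methylcyclohexa-1,4-diene and join it to 7 by a Lewis-acid-catalysed inverse-demand hetero-Diels–Alder reaction, then hydrolyse to 8. Absolute control would then come from a chiral Lewis acid or from the reagent-controlled epoxidation in step 7.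
- **Step 4 (level of syn selectivity and ee with an enone acceptor).** Fallback: run the addition with the achiral pyrrolidine analogue of 4 to get racemic syn-8, carry it to racemic 10, and resolve at step 7. The catalyst-controlled Shi epoxidation converts the two enantiomers into separable diastereomeric epoxides, and only the anti-epoxide is advanced.
- **Steps 7–8 (acid-labile vinyl epoxide; regiochemistry and reversibility of the Pd etherification).** Fallback: singlet-oxygen [4+2] on 10 to the endoperoxide anti to the side chain, thiourea reduction to the cis-1,4-diol, silylation of the less hindered C4–OH, SNAr of the C1 alkoxide on 4-fluoro-3-methoxybenzaldehyde, then desilylation to 13.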